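**Remark (assumption):** the target has no stereocentre and no stereogenic double bond (the enoate β-carbon carries two methyl groups). It is achiral, so "single enantiomer" sets no stereochemical task.

**Retrosynthetic overview**
1. The thenylic ester C–O bond is cut to the bithienyl methanol and 3-methylbut-2-enoic acid; the C5'–C(sp) bond is cut to a 5'-bromobithiophene and but-3-ynyl 3-methylbutanoate (Sonogashira).
2. Key disconnection: ring A (S1, C2, C3, C4, C5; CH2O on C2, ring B on C5) is opened at S1–C2 and S1–C5 to a conjugated 1,3-diyne plus sulfide, so the C5–C2' bithienyl bond is made as an alkynyl–thienyl bond and never as a biaryl coupling.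
3. This copies the presumed biogenesis of the Asteraceae bithiophenes: the unbranched C13 chain of the target (CH2–C4–C4–C≡C–CH2–CH2) is that of a polyacetylene that takes up sulfur across a diyne.
4. Three components meet in one flask: 2-bromo-5-iodothiophene (ring B), a C5 silyl diynol (C2–C5 and the CH2OH carbon) and sodium sulfide (S1).
5. Ring order: ring B is bought; ring A is the only ring closed (step 3, 5-endo-dig). No oxygen protecting group is used.

Key step: step 3

**Step 1**
Reactants: 1 but-3-yn-1-ol; 2 3-methylbutanoyl chloride
Product: 3 but-3-yn-1-yl 3-methylbutanoate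
Conditions: pyridine (1.5 equiv), DMAP (5 mol%), CH2Cl2, 0 °C to rt
Reagents that add atoms: none
Why: DMAP-catalysed nucleophilic acyl substitution of a primary alcohol by an acid chloride; the terminal alkyne is inert, so the isovalerate is in place before any coupling.

**Step 2**
Reactants: 4 1,4-bis(trimethylsilyl)buta-1,3-diyne
Product: 6 5-(trimethylsilyl)penta-2,4-diyn-1-ol, via lithium 4-(trimethylsilyl)buta-1,3-diyn-1-ide 5 (not isolated)
Conditions: MeLi·LiBr (1.0 equiv), THF, rt, 4 h; then (CH2O)n, −78 °C to rt; H2O
Reagents that add atoms: paraformaldehyde (source of formaldehyde), C=O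
Why: Methyllithium attacks one silicon and expels the diynide (selective mono-desilylation, because the anionic diynide resists a second attack at the remote silicon), and this acetylide adds 1,2 to formaldehyde to give the primary propargylic alcohol.

**Step 3**
Reactants: 6 5-(trimethylsilyl)penta-2,4-diyn-1-ol; 7 2-bromo-5-iodothiophene
Product: 10 (5'-bromo-[2,2'-bithiophen]-5-yl)methanol, via penta-2,4-diyn-1-ol 8 (not isolated), via 5-(5-bromothiophen-2-yl)penta-2,4-diyn-1-ol 9 (not isolated)
Conditions: PdCl2(PPh3)2 (3 mol%), CuI (5 mol%), K2CO3 (0.2 equiv), MeOH/THF/Et3N, Ar, rt; then Na2S·9H2O (3 equiv), DMSO, 55 °C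
Reagents that add atoms: sodium sulfide (used as the nonahydrate), [Na+].[Na+].[S-2]
Why: Methanolysis of the C–Si bond releases the terminal diyne 8 slowly, and its copper acetylide couples (Sonogashira) with the C–I bond of 7 at room temperature, where the C–Br bond does not undergo oxidative addition, to give the aryl diyne 9; this sets the C5–C2' bond of the target as a C(sp)–C(sp2) bond. Hydrosulfide then adds anti across one triple bond of 9 (nucleophilic thiol–yne addition to an activated 1,3-diyne) to give a Z-enyne thiolate with sulfur cis to the remaining alkyne, and this closes ring A by 5-endo-dig attack on the distal alkyne carbon, followed by protonation to the aromatic thiophene. The closest known reaction type is the sulfide cyclisation of 1,3-diynes to 2,5-disubstituted thiophenes, which has also been run in one pot after a Pd/Cu alkyne coupling. No stereocentre is formed, and the regiochemistry of the first C–S bond does not matter, because attack at either diyne terminus leads to the same thiophene. The selectivities needed are iodide over bromide (secured by the large rate difference at room temperature), cross-coupling over homocoupling of 8 (secured by its slow release under argon), and reaction at the diyne only (the bromothiophene and the primary alcohol are inert to sulfide at 55 °C, and sulfide deactivates the palladium before the C–Br bond can react).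

**Step 4**
Reactants: 10 (5'-bromo-[2,2'-bithiophen]-5-yl)methanol; 3 but-3-yn-1-yl 3-methylbutanoate
Product: 11 4-[5'-(hydroxymethyl)-[2,2'-bithiophen]-5-yl]but-3-yn-1-yl 3-methylbutanoate
Conditions: PdCl2(PPh3)2 (5 mol%), CuI (5 mol%), Et3N/THF 1:1, Ar, 60 °C
Reagents that add atoms: none
Why: Sonogashira coupling of a 5-bromo-2,2'-bithiophene with a terminal alkyne; the free primary alcohol is tolerated, and a tertiary amine base avoids aminolysis of the isovalerate.

**Step 5**
Reactants: 11 4-[5'-(hydroxymethyl)-[2,2'-bithiophen]-5-yl]but-3-yn-1-yl 3-methylbutanoate; 12 3-methylbut-2-enoic acid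
Product: 13 {5'-[4-(3-methylbutanoyloxy)but-1-yn-1-yl]-[2,2'-bithiophen]-5-yl}methyl 3-methylbut-2-enoate (target)
Conditions: DCC (1.2 equiv), DMAP (10 mol%), CH2Cl2, 0 °C to rt, dark
Reagents that add atoms: none
Why: Steglich esterification of the only free hydroxyl; activating the acid as an O-acylisourea at 0 °C with catalytic DMAP avoids the vinylketene pathway that moves the double bond out of conjugation, and the near-neutral conditions spare the acid-sensitive thenylic C–O bond and the alkyne.

**Compound list**
1 | but-3-yn-1-ol | C#CCCO | starting material
2 | 3-methylbutanoyl chloride | CC(C)CC(=O)Cl | starting material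
3 | but-3-yn-1-yl 3-methylbutanoate | C#CCCOC(=O)CC(C)C | intermediate
4 | 1,4-bis(trimethylsilyl)buta-1,3-diyne | C[Si](C)(C)C#CC#C[Si](C)(C)C | starting material
5 | lithium 4-(trimethylsilyl)buta-1,3-diyn-1-ide | [Li]C#CC#C[Si](C)(C)C | intermediate (not isolated)
6 | 5-(trimethylsilyl)penta-2,4-diyn-1-ol | C[Si](C)(C)C#CC#CCO | intermediate
7 | 2-bromo-5-iodothiophene | Brc1ccc(I)s1 | starting material
8 | penta-2,4-diyn-1-ol | C#CC#CCO | intermediate (not isolated)
9 | 5-(5-bromothiophen-2-yl)penta-2,4-diyn-1-ol | OCC#CC#Cc1ccc(Br)s1 | intermediate (not isolated)
10 | (5'-bromo-[2,2'-bithiophen]-5-yl)methanol | OCc1ccc(-c2ccc(Br)s2)s1 | intermediate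
11 | 4-[5'-(hydroxymethyl)-[2,2'-bithiophen]-5-yl]but-3-yn-1-yl 3-methylbutanoate | OCc1ccc(-c2ccc(C#CCCOC(=O)CC(C)C)s2)s1 | intermediate
12 | 3-methylbut-2-enoic acid | CC(C)=CC(=O)O | starting material
13 | {5'-[4-(3-methylbutanoyloxy)but-1-yn-1-yl]-[2,2'-bithiophen]-5-yl}methyl 3-methylbut-2-enoate | CC(C)=CC(=O)OCc1ccc(-c2ccc(C#CCCOC(=O)CC(C)C)s2)s1 | target

**Step count**
Total steps: 5. Longest linear sequence: 4 (steps 2, 3, 4, 5, starting from 4); step 1 is a one-step side branch that joins at step 4.

**Steps most likely to fail**

1. Step 3. The terminal diyne released in the flask may dimerise oxidatively or polymerise before it cross-couples, and the sulfide may give open-chain adducts instead of closing the ring. The fallback gives up the ring construction and sets out from 7. Suzuki–Miyaura coupling at the C–I bond with commercial (5-formylthiophen-2-yl)boronic acid (Pd(PPh3)4, K2CO3, DME/H2O, 50 °C, 1.0 equiv of the boronic acid) should give 5'-bromo-[2,2'-bithiophene]-5-carbaldehyde F1. Reduction with NaBH4 in MeOH/THF at 0 °C should then give 10, where the route is rejoined.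

2. Step 4. Oxidative addition into the electron-rich bromobithiophene may be slow, so that copper-mediated dimerisation consumes the alkyne. The fallback is a copper-free Stille alkynylation and sets out from 3. Heating 3 with tributyltin methoxide (neat, 60 °C, methanol removed under reduced pressure) should give 4-(tributylstannyl)but-3-yn-1-yl 3-methylbutanoate F2. Coupling of this stannane with 10 (Pd(PPh3)4, toluene, 90 °C) should give 11, where the route is rejoined.

3. Step 5. During acid activation the double bond may migrate out of conjugation, or the O-acylisourea may rearrange to an unreactive N-acylurea. The fallback activates the alcohol instead of the acid and sets out from 11. A Mitsunobu esterification with 12 (PPh3, DIAD, THF, 0 °C to rt) should give 13 directly. This fallback makes no new compound (F0).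

**Further compounds**
F1 | step 3 | 5'-bromo-[2,2'-bithiophene]-5-carbaldehyde | O=Cc1ccc(-c2ccc(Br)s2)s1
F2 | step 4 | 4-(tributylstannyl)but-3-yn-1-yl 3-methylbutanoate | CCCC[Sn](CCCC)(CCCC)C#CCCOC(=O)CC(C)C
F0 | step 5 | none | none
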